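**Retrosynthetic overview**
- Target ⇒ cut the CH2–aryl bond of the C8 benzyl group: apigenin C7/C8 o-quinone methide + 4-hydroxyphenylboronic acid (new deaminative boron-to-carbon aryl transfer from the C8 Mannich base).
- C8 Mannich base ⇒ apigenin + bis(dimethylamino)methane (C8–CH2 bond; regiochemistry fixed here).
- Apigenin ⇒ tri-O-benzylapigenin ⇒ 2′-hydroxychalcone by oxidative cyclisation (O1–C2 bond).
- Chalcone ⇒ 4,6-di-O-benzylphloroacetophenone + 4-(benzyloxy)benzaldehyde (Claisen–Schmidt).
- Ring order: the three benzenoid rings are bought; the only ring built is the γ-pyranone (step 3), before the C8 side chain is attached.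

Assumption: the target is achiral (no stereocentre, no stereogenic axis), so the "single enantiomer" requirement needs no stereocontrol; the racemic aldol and flavanone intermediates lose their stereocentres in the step in which they form.

**Step 1**
Reactants: 1 2′,4′,6′-trihydroxyacetophenone
Product: 2 1-[2,4-bis(benzyloxy)-6-hydroxyphenyl]ethan-1-one
Conditions: BnBr (2.05 equiv), K2CO3 (2.1 equiv), DMF, 0 °C to rt
Reagents that add atoms: benzyl bromide, BrCc1ccccc1
Why: Williamson etherification in which the 4-OH and one ortho-OH are alkylated while the remaining ortho-OH, deactivated by its hydrogen bond to the acetyl C=O, stays free and later allows only one mode of pyranone closure.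

**Step 2**
Reactants: 2 1-[2,4-bis(benzyloxy)-6-hydroxyphenyl]ethan-1-one; 3 4-(benzyloxy)benzaldehyde
Product: 5 (E)-1-[2,4-bis(benzyloxy)-6-hydroxyphenyl]-3-[4-(benzyloxy)phenyl]prop-2-en-1-one, via β-hydroxy ketone 4 (not isolated)
Conditions: KOH (50% aq.), EtOH/THF 3:1, rt, 36 h; then 1 M HCl to pH 4
Reagents that add atoms: none
Why: Claisen–Schmidt condensation (crossed aldol addition to the non-enolisable aldehyde, then E1cB dehydration of 4) gives the conjugated (E)-enone as the thermodynamic product, and benzyl ethers are stable to base.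

**Step 3**
Reactants: 5 (E)-1-[2,4-bis(benzyloxy)-6-hydroxyphenyl]-3-[4-(benzyloxy)phenyl]prop-2-en-1-one
Product: 7 5,7-bis(benzyloxy)-2-[4-(benzyloxy)phenyl]-4H-chromen-4-one, via racemic flavanone 6 (not isolated)
Conditions: I2 (10 mol%), DMSO, 130 °C, 3 h
Reagents that add atoms: none
Why: Iodine-catalysed oxidative cyclisation in DMSO, in which oxa-Michael addition of the single free phenol closes the pyranone ring to flavanone 6, α-iodination and loss of HI give the flavone, and DMSO reoxidises HI to I2, so the stereocentre of 6 is destroyed.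

**Step 4**
Reactants: 7 5,7-bis(benzyloxy)-2-[4-(benzyloxy)phenyl]-4H-chromen-4-one
Product: 8 5,7-dihydroxy-2-(4-hydroxyphenyl)-4H-chromen-4-one (apigenin)
Conditions: H2 (1 atm), 10% Pd/C, THF/MeOH 1:1, rt
Reagents that add atoms: none
Why: Catalytic hydrogenolysis cleaves the three aryl benzyl ethers, and at 1 atm and room temperature the flavone C2=C3/C4=O vinylogous ester is not reduced.

**Step 5**
Reactants: 8 5,7-dihydroxy-2-(4-hydroxyphenyl)-4H-chromen-4-one; 9 bis(dimethylamino)methane
Product: 10 8-[(dimethylamino)methyl]-5,7-dihydroxy-2-(4-hydroxyphenyl)-4H-chromen-4-one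
Conditions: 9 (1.05 equiv), 1,4-dioxane/i-PrOH 1:1, 80 °C, 3 h; precipitate collected
Reagents that add atoms: none
Why: Phenolic Mannich reaction with an aminal, in which the iminium equivalent is delivered ortho to the most acidic 7-OH and C8 (para to the 5-OH) is the kinetically preferred site of 5,7-dihydroxyflavones, while the near-stoichiometric aminal limits the 6,8-bis adduct.

**Step 6**
Reactants: 10 8-[(dimethylamino)methyl]-5,7-dihydroxy-2-(4-hydroxyphenyl)-4H-chromen-4-one; 11 4-hydroxyphenylboronic acid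
Product: 14 5,7-dihydroxy-8-(4-hydroxybenzyl)-2-(4-hydroxyphenyl)-4H-chromen-4-one, via o-quinone methide 12 (not isolated), via aryl borate 13 (not isolated)
Conditions: 11 (3 equiv), 4 Å MS, 1,4-dioxane/DMF 4:1, 110 °C, N2 sweep, 8 h; then 1 M HCl/MeOH work-up
Reagents that add atoms: none
Why: Proposed new method: a deaminative boron-to-carbon aryl transfer in which thermal loss of volatile Me2NH from the zwitterionic Mannich base unmasks the C7(=O)/C8(=CH2) o-quinone methide 12, its carbonyl oxygen binds the boronic acid to form a boron "ate" complex, and the 4-hydroxyphenyl group migrates ipso-specifically from boron to the exocyclic CH2 through a six-membered transition state driven by rearomatisation of ring A, giving borate 13 that is hydrolysed on work-up; it forms the CH2–aryl bond of the diarylmethane with no stereocentre created, and the closest known reaction types are the Petasis borono-Mannich reaction and the diol-catalysed 1,4-addition of aryl and alkenyl boronates to o-quinone methides, which to my knowledge have not been shown for a flavone-derived o-quinone methide, for a Mannich-base precursor, or on an unprotected polyphenol.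

**Compound list**
1 | 2′,4′,6′-trihydroxyacetophenone | CC(=O)c1c(O)cc(O)cc1O | starting material
2 | 1-[2,4-bis(benzyloxy)-6-hydroxyphenyl]ethan-1-one | CC(=O)c1c(O)cc(OCc2ccccc2)cc1OCc1ccccc1 | intermediate
3 | 4-(benzyloxy)benzaldehyde | O=Cc1ccc(OCc2ccccc2)cc1 | starting material
4 | 1-[2,4-bis(benzyloxy)-6-hydroxyphenyl]-3-[4-(benzyloxy)phenyl]-3-hydroxypropan-1-one (racemic; not isolated) | O=C(CC(O)c1ccc(OCc2ccccc2)cc1)c1c(O)cc(OCc2ccccc2)cc1OCc1ccccc1 | intermediate
5 | (E)-1-[2,4-bis(benzyloxy)-6-hydroxyphenyl]-3-[4-(benzyloxy)phenyl]prop-2-en-1-one | O=C(/C=C/c1ccc(OCc2ccccc2)cc1)c1c(O)cc(OCc2ccccc2)cc1OCc1ccccc1 | intermediate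
6 | 5,7-bis(benzyloxy)-2-[4-(benzyloxy)phenyl]chroman-4-one (racemic; not isolated) | O=C1CC(c2ccc(OCc3ccccc3)cc2)Oc2cc(OCc3ccccc3)cc(OCc3ccccc3)c21 | intermediate
7 | 5,7-bis(benzyloxy)-2-[4-(benzyloxy)phenyl]-4H-chromen-4-one | O=c1cc(-c2ccc(OCc3ccccc3)cc2)oc2cc(OCc3ccccc3)cc(OCc3ccccc3)c12 | intermediate
8 | 5,7-dihydroxy-2-(4-hydroxyphenyl)-4H-chromen-4-one (apigenin) | O=c1cc(-c2ccc(O)cc2)oc2cc(O)cc(O)c12 | intermediate
9 | bis(dimethylamino)methane | CN(C)CN(C)C | starting material
10 | 8-[(dimethylamino)methyl]-5,7-dihydroxy-2-(4-hydroxyphenyl)-4H-chromen-4-one | O=c1cc(-c2ccc(O)cc2)oc2c(CN(C)C)c(O)cc(O)c12 | intermediate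
11 | 4-hydroxyphenylboronic acid | OB(O)c1ccc(O)cc1 | starting material
12 | 5-hydroxy-2-(4-hydroxyphenyl)-8-methylidene-4H-chromene-4,7(8H)-dione (o-quinone methide; not isolated) | C=C1C(=O)C=C(O)C2=C1OC(=CC2=O)c1ccc(O)cc1 | intermediate
13 | 5-hydroxy-8-(4-hydroxybenzyl)-2-(4-hydroxyphenyl)-4-oxo-4H-chromen-7-yl dihydrogen borate (not isolated) | O=c1cc(-c2ccc(O)cc2)oc2c(Cc3ccc(O)cc3)c(OB(O)O)cc(O)c12 | intermediate
14 | 5,7-dihydroxy-8-(4-hydroxybenzyl)-2-(4-hydroxyphenyl)-4H-chromen-4-one (achiral) | O=c1cc(-c2ccc(O)cc2)oc2c(Cc3ccc(O)cc3)c(O)cc(O)c12 | target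

**Totals**
Total step count: 6. Longest linear sequence: 6 steps (1 → 2 → 5 → 7 → 8 → 10 → 14).

**Three steps most likely to fail**

Step 6 (the proposed new step). Risks are oligomerisation of the o-quinone methide to methylene-bridged dimers, protodeboronation of 11, and attack by the free phenol of 11 instead of aryl transfer. The fallback uses known chemistry, sets out from 7 and comes back to the route at 14. Electrophilic iodination of 7 (NIS, cat. TFA, MeCN/CH2Cl2, rt; C8 is the innate SEAr site of 5,7-di-O-alkylflavones) gives 5,7-bis(benzyloxy)-2-[4-(benzyloxy)phenyl]-8-iodo-4H-chromen-4-one F1. Commercial 4-(benzyloxy)benzyl chloride with Zn dust/LiCl in THF gives [4-(benzyloxy)benzyl]zinc chloride F2. Negishi coupling of F1 with F2 (Pd(OAc)2/SPhos, THF, rt to 50 °C) gives 5,7-bis(benzyloxy)-8-[4-(benzyloxy)benzyl]-2-[4-(benzyloxy)phenyl]-4H-chromen-4-one F3. Hydrogenolysis of all four benzyl ethers (H2, Pd/C, THF/MeOH) then gives 14.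

Step 5 (Mannich regioselectivity). Risks are the C6 isomer and the 6,8-bis adduct. The fallback moves the regiochemical decision to a halogenation of the fully protected flavone; it sets out from 7 and comes back at 10. NBS (1.05 equiv, DMF, rt) gives 5,7-bis(benzyloxy)-2-[4-(benzyloxy)phenyl]-8-bromo-4H-chromen-4-one F4. Suzuki–Miyaura aminomethylation with potassium (dimethylaminomethyl)trifluoroborate (Pd(OAc)2/XPhos, Cs2CO3, THF/H2O, 80 °C) gives 5,7-bis(benzyloxy)-2-[4-(benzyloxy)phenyl]-8-[(dimethylamino)methyl]-4H-chromen-4-one F5. Lewis-acid debenzylation (BCl3, pentamethylbenzene, CH2Cl2, −78 °C; used instead of hydrogenolysis, which would also cleave the benzylic C–N bond) gives 10.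

Step 1 (selective bis-O-benzylation). Risks are mono- and tri-O-benzyl products and C-benzylation. The fallback replaces kinetic selectivity by protect-all then chelation-controlled deprotection; it sets out from 1 and comes back at 2. Exhaustive benzylation (BnBr 3.5 equiv, K2CO3, DMF, 60 °C) gives 1-[2,4,6-tris(benzyloxy)phenyl]ethan-1-one F6. MgBr2·OEt2 (toluene/Et2O, reflux) then removes only one benzyl group ortho to the ketone and gives 2.

**Further compounds**
F1 | step 6 | 5,7-bis(benzyloxy)-2-[4-(benzyloxy)phenyl]-8-iodo-4H-chromen-4-one | O=c1cc(-c2ccc(OCc3ccccc3)cc2)oc2c(I)c(OCc3ccccc3)cc(OCc3ccccc3)c12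
F2 | step 6 | [4-(benzyloxy)benzyl]zinc chloride | Cl[Zn]Cc1ccc(OCc2ccccc2)cc1
F3 | step 6 | 5,7-bis(benzyloxy)-8-[4-(benzyloxy)benzyl]-2-[4-(benzyloxy)phenyl]-4H-chromen-4-one | O=c1cc(-c2ccc(OCc3ccccc3)cc2)oc2c(Cc3ccc(OCc4ccccc4)cc3)c(OCc3ccccc3)cc(OCc3ccccc3)c12
F4 | step 5 | 5,7-bis(benzyloxy)-2-[4-(benzyloxy)phenyl]-8-bromo-4H-chromen-4-one | O=c1cc(-c2ccc(OCc3ccccc3)cc2)oc2c(Br)c(OCc3ccccc3)cc(OCc3ccccc3)c12
F5 | step 5 | 5,7-bis(benzyloxy)-2-[4-(benzyloxy)phenyl]-8-[(dimethylamino)methyl]-4H-chromen-4-one | O=c1cc(-c2ccc(OCc3ccccc3)cc2)oc2c(CN(C)C)c(OCc3ccccc3)cc(OCc3ccccc3)c12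
F6 | step 1 | 1-[2,4,6-tris(benzyloxy)phenyl]ethan-1-one | CC(=O)c1c(OCc2ccccc2)cc(OCc2ccccc2)cc1OCc1ccccc1
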